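# Proposed total synthesis of vismiaphenone D by double ortho-quinone methide capture

Numbers 1–15 are defined in the steps and collected in the list after them. Compound 9 is the bis-Mannich base, 10 the alkenyl Grignard reagent and 15 the target.

## Analysis of the target

Vismiaphenone D (15, C24H28O5) is a benzophenone: two benzene rings joined through one ketone carbon, with no further ring. Ring B is a plain 4-hydroxyphenyl group. Ring A is fully substituted, with the aroyl group at C1, free hydroxyls at C2 and C6, 3-methylbut-2-enyl (prenyl) chains at C3 and C5, and a methoxy group at C4. The axis through C1 and C4 relates C2 to C6 and C3 to C5, there is no stereocentre, and each alkene ends in two methyl groups, so the molecule is achiral and no configuration has to be set.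

Each prenyl group lies ortho to a free phenol. Brønsted or Lewis acids close such a pair to a 2,2-dimethylchroman, and hydrogenation saturates the alkenes, so every acidic or reductive deprotection should be finished before the prenyl groups arrive.

The hard part is chemoselectivity on ring A. Acylphloroglucinol anions are ambident: with allylic halides they give O-alkylation, geminal dialkylation with dearomatisation and mono/di mixtures. In addition, one of the three ring-A oxygens must be singled out as the methyl ether while a fourth phenol sits on ring B.

The plan rests on one structural feature. The benzylic CH2 on C3 is ortho to the C2 hydroxyl and the benzylic CH2 on C5 is ortho to the C6 hydroxyl, and a phenol with an ortho CH2–Nu unit is the retron of nucleophilic addition to the exocyclic carbon of an ortho-quinone methide. Cutting each prenyl chain between its CH2 and its vinylic CH reduces it to two pieces: a one-carbon unit that electrophilic aminomethylation can place on C3 and C5, and an isobutenyl anion, available as the commercial reagent 10.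

## Retrosynthetic reasoning

**Disconnection 1 (15 ⇒ 9 + two 10).** The bonds cut are the CH2–CH= bonds inside the two prenyl chains.
- The more obvious cut, between ring and CH2, would ask an ambident phloroglucinol anion to react with an allylic electrophile exactly twice at carbon and never at oxygen.
- The chosen cut makes ring A the electrophile instead. In the forward direction 9 is N-methylated to 11 and deprotonated by 10, and each ortho phenoxide pushes out its ammonium group.
- The quinone methides 12 and 14 accept the alkenyl carbon of 10 at the exocyclic CH2 and rearomatise (12 → 13, 14 → 15).
- The gain is two skeletal bonds in one flask, no allylic transposition and no O- or gem-alkylation. The prenyl groups also appear only in the last operation.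
- The forward reaction has to beat addition to the ketone and self-condensation of the quinone methides.

**Disconnection 2 (9 ⇒ 6 + two 7).** The C3–CH2 and C5–CH2 bonds are cut.
- C3 and C5 are the only open positions of ring A in 6 and its most nucleophilic carbons.
- An iminium electrophile substitutes there with rearomatisation, so each position receives exactly one carbon and over-alkylation is impossible.
- The reaction passes through 8 and must be driven to 9 before 8 can lose its amine.
- It must also leave the less nucleophilic ring B alone.

**Disconnection 3 (6 ⇒ 4).** No skeletal bond is cut, only three O–C bonds: the O–CH3 bonds at C2 and C6 and the O–CH2Ph bond at C4'.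
- Differentiating the C4 oxygen by selective methylation of a tetraphenol would be unreliable, because the ring-B phenol competes.
- Selective cleavage works in the opposite sense. A boron halide held by the ketone oxygen reaches only the two ortho methoxy groups, so the C4 methyl ether is what remains.
- The cleavage runs through 5. All Lewis-acid chemistry is thereby finished before any alkene is present.

**Disconnection 4 (4 ⇒ 1 + 2).** The C1–C(=O) bond is cut.
- Ring A is the natural nucleophile, and in 1 its three open positions are equivalent, so a Friedel–Crafts acylation has no regiochemical choice and stops after one acylation.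
- The acid 2 is activated in the flask as 3.
- Its benzyl ether keeps the ring-B phenol from being acylated and is later removed in the same operation as the two methyl ethers, so it costs no step.

## Alternatives that were turned down

**Alternative 1:** Ring A is dismantled completely and rebuilt by a Danheiser-type benzannulation.
- *Disconnection and key step.* Ketene A1 and 1-methoxy-5-methylhex-4-en-1-yne A2 combine by [2+2] cycloaddition to 3-methoxy-2-prenylcyclobutenone A3. A3 is then heated with a second molecule of A2. Four-electron ring opening, ketene–alkyne [2+2], a second ring opening and six-electron closure place the alkyne carbons at C3 and C4 (target numbering). The new bonds are C2–C3 and C4–C5, and the product is 3,5-dimethoxy-2,4-diprenylphenol A4.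
- *For it.* One alkyne is used twice, both prenyl groups are carbon-bound from the start, and the pericyclic cascade fixes the positions of all five substituents. On regiochemical certainty of prenyl placement it is stronger than the chosen route, whose C–C bond formation depends on a reactive intermediate behaving well twice.
- *Against it.* A4 lacks the aroyl group and carries one methyl ether too many. The last open ring carbon would have to be aroylated, and the methoxy group next to the new ketone cleaved with a Lewis acid. Both operations would run on a ring that already holds prenyl/phenol pairs prone to chroman closure, and the ring-B phenol would still need unmasking. A1 is a toxic gas that must be generated, A2 is not an article of commerce, and the intermediate ketenes carry tethered trisubstituted alkenes that can undergo intramolecular [2+2] cycloaddition.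
- *Comparison.* The chosen plan buys ring A ready-made, needs about half the steps, and exposes the alkenes to nothing after they are formed.

**Alternative 2:** Ring A is cut at C1–C2 and C1–C6 into a five-carbon and a one-carbon piece.
- *Disconnection and key step.* The methyl carbon of 4-allyloxyacetophenone A6, as its enolate, is acylated twice by the two ester groups of dimethyl 3-methoxy-2,4-diprenylglutaconate A5. The ring closes and aromatises to 4'-O-allyl vismiaphenone D A7.
- *For it.* The approach uses the symmetry of ring A and forms the whole skeleton in one step with the C4 oxygen already differentiated. It ends with a palladium-catalysed deallylation that prenyl groups tolerate. On mildness of the endgame and absence of any organometallic near the ketone it equals or betters the chosen route.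
- *Against it.* A5 has an acidic γ-hydrogen, so the ketone enolate should deprotonate it to a delocalised dienolate in which both esters are switched off. One ester is a vinylogous carbonate and both are α-branched. After the first acylation the nucleophile is a stabilised 1,3-diketone enolate, which tends to close through oxygen to a pyranone rather than through carbon. Addition–elimination at the methoxy-bearing carbon is a further escape. A5 itself requires a twofold, position-selective C-prenylation of a 1,3-dicarbonyl diester and an O-methylation, which brings back the ambident-alkylation problem.
- *Comparison.* The chosen plan puts all its risk in one step, whose individual events (elimination, conjugate addition) are each favourable, and reaches that step by three conventional reactions.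

**Alternative 3:** Ring B is built by cycloaddition.
- *Disconnection and key step.* The ethynyl ketone A8, 1-[4-methoxy-2,6-bis(methoxymethoxy)-3,5-diprenylphenyl]prop-2-yn-1-one, reacts with Danishefsky's diene A9. The alkyne carbons become C1' and C6', and the new bonds are C1'–C2' and C5'–C6'. Loss of the methoxy and silyl groups aromatises the adduct to vismiaphenone D 2,6-bis(methoxymethyl) ether A10.
- *For it.* The regiochemistry of this diene with ynones is dependable and puts the oxygen para to the ketone. The conditions are neutral, and the 4'-phenol appears without a protecting group. In reliability of the key step itself it is stronger than the chosen route.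
- *Against it.* The key step is spent on a 4-hydroxyphenyl ring that can be bought as part of 2, while the real problem, the hexasubstituted diprenylated ring A, is merely moved into the synthesis of A8. That synthesis still needs a double prenylation, followed by one-carbon and two-carbon homologation and oxidation at a position flanked on both sides. Removal of the two acetals from A10 needs acid just as each liberated phenol comes to lie next to a prenyl group.
- *Comparison.* The route is much longer, whereas the chosen plan addresses ring A directly and ends at 15 with no deprotection.

Key step: step 4

Remark on the chemistry: 15 contains no stereogenic element, so the compound asked for is the achiral molecule itself; species present in the flask as magnesium phenoxides or boron aryloxides are named and drawn as the parent phenols.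

## Route

**Step 1**
Reactants: 1 1,3,5-trimethoxybenzene; 2 4-(benzyloxy)benzoic acid
Product: 4 4'-benzyloxy-2,4,6-trimethoxybenzophenone, via 4-(benzyloxy)benzoic trifluoroacetic anhydride 3 (not isolated)
Conditions: 2, (CF3CO)2O (1.3 equiv), CH2Cl2, 0 °C; then 1, 0 °C → rt
Reagents that add atoms: trifluoroacetic anhydride, O=C(OC(=O)C(F)(F)F)C(F)(F)F (supplies the CF3CO group of 3; none of its atoms remain in 4)
Why: Friedel–Crafts acylation through a mixed carboxylic–trifluoroacetic anhydride: 3 ionises towards the alkoxy-stabilised aroyl cation, which the very electron-rich 1 captures without a metal Lewis acid, so the benzyl and methyl ethers stay intact. The three open positions of 1 are equivalent and the twisted, deactivated ketone 4 does not react again; preforming 3 with little excess anhydride keeps trifluoroacetylation of 1 down.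

**Step 2**
Reactants: 4 4'-benzyloxy-2,4,6-trimethoxybenzophenone
Product: 6 2,6,4'-trihydroxy-4-methoxybenzophenone, via 2,4'-dihydroxy-4,6-dimethoxybenzophenone 5 (not isolated)
Conditions: BCl3 (1 M in CH2Cl2, 6 equiv), C6HMe5 (3 equiv), CH2Cl2, −78 °C → rt; then 1 M aq. HCl/THF
Reagents that add atoms: none
Why: Chelation-directed boron trichloride ether cleavage: boron held by the ketone oxygen reaches only the C2 and C6 methoxy oxygens, so chloride removes the first methyl group quickly (to 5) and the second on warming with excess reagent, while the remote, weakly basic C4 methoxy group is left. The aryl benzyl ether falls to the same reagent at low temperature, and pentamethylbenzene takes up the benzyl cation by Friedel–Crafts alkylation before it can attack C3 or C5 of ring A.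

**Step 3**
Reactants: 6 2,6,4'-trihydroxy-4-methoxybenzophenone; 7 N,N-dimethylmethyleneiminium iodide (Eschenmoser's salt)
Product: 9 3,5-bis(dimethylaminomethyl)-2,6,4'-trihydroxy-4-methoxybenzophenone, via mono-Mannich base 8 (not isolated)
Conditions: 7 (2.3 equiv), K2CO3 (2.5 equiv), MeCN, 0 °C → rt; pH 7–8 buffer work-up
Reagents that add atoms: N,N-dimethylmethyleneiminium iodide (7), C=[N+](C)C.[I-]
Why: Twofold Mannich aminomethylation with a preformed iminium salt: C3 and C5 are the only open positions of ring A, each activated by two phenol oxygens and the methoxy group, and are far more nucleophilic than C3'/C5' of ring B, whose phenol is conjugated with the ketone. Every substitution ends in rearomatisation, so exactly one carbon is placed per position, and cold anhydrous conditions with a slight excess of 7 carry 8 on to 9 before it can lose amine.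

**Step 4**
Reactants: 9 3,5-bis(dimethylaminomethyl)-2,6,4'-trihydroxy-4-methoxybenzophenone; 10 2-methylprop-1-enylmagnesium bromide
Product: 15 vismiaphenone D, via bis(trimethylammonium) diiodide 11 (not isolated), via first ortho-quinone methide 12 (not isolated), via monoprenyl ammonium iodide 13 (not isolated), via second ortho-quinone methide 14 (not isolated)
Conditions: MeI (3 equiv), THF, rt, dark; volatiles removed in vacuo; THF, −78 °C, 10 (0.5 M in THF, 8 equiv), −78 °C → rt; sat. aq. NH4Cl
Reagents that add atoms: 2-methylprop-1-enylmagnesium bromide (10), CC(C)=C[Mg]Br; iodomethane, CI (supplies the N-methyl groups of 11, 12 and 13; none of its atoms remain in 15)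
Why: Iodomethane quaternises the two benzylic dimethylamino groups of 9 (Menshutkin reaction; the neutral, hydrogen-bonded phenols should not compete) to give 11, and the excess is stripped off before the organometallic is added. At −78 °C the first three equivalents of 10 only deprotonate the phenols; on warming the C2 phenoxide expels trimethylamine to give ortho-quinone methide 12, and 10 delivers its alkenyl carbon to the exocyclic CH2 in a 1,4-addition driven by rearomatisation, giving 13. A ring A with both methylenes unmasked has no closed-shell structure, so the second elimination (C6 phenoxide, to 14) can only follow the first addition, and the second addition gives the tris-phenoxide of 15, which ammonium chloride protonates without endangering the prenyl/phenol pairs. The closest known reaction type is the addition of organomagnesium reagents, alkenyl ones included, to ortho-quinone methides released by phenoxide-triggered elimination from ortho-hydroxybenzyl ammonium salts, acetates or carbonates; what goes beyond it here is only the twofold execution and the free diaryl ketone. No ring closes and no stereocentre or stereogenic alkene is formed. The first selectivity needed is conjugate over carbonyl addition: the ketone is flanked by two ortho magnesium phenoxides, twisted out of conjugation and fed by three phenoxide donors, so it behaves as a vinylogous carboxylate, whereas the exocyclic CH2 is unhindered. The second is capture over oligomerisation: all phenoxides are formed cold before any quinone methide is released, each quinone methide is born in a large excess of nucleophile, only one can exist per molecule at a time, and no open ring carbon is left to attack it. Because the new bond is made at the sp2 carbon of 10, the alkene ends up in the prenyl position without allylic transposition, and O-alkylation or geminal dialkylation cannot occur.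

## Compound list

1 | 1,3,5-trimethoxybenzene | COc1cc(OC)cc(OC)c1 | starting material
2 | 4-(benzyloxy)benzoic acid | O=C(O)c1ccc(OCc2ccccc2)cc1 | starting material
3 | 4-(benzyloxy)benzoic trifluoroacetic anhydride | O=C(OC(=O)C(F)(F)F)c1ccc(OCc2ccccc2)cc1 | intermediate
4 | 4'-benzyloxy-2,4,6-trimethoxybenzophenone | COc1cc(OC)c(C(=O)c2ccc(OCc3ccccc3)cc2)c(OC)c1 | intermediate
5 | 2,4'-dihydroxy-4,6-dimethoxybenzophenone | COc1cc(O)c(C(=O)c2ccc(O)cc2)c(OC)c1 | intermediate
6 | 2,6,4'-trihydroxy-4-methoxybenzophenone | COc1cc(O)c(C(=O)c2ccc(O)cc2)c(O)c1 | intermediate
7 | N,N-dimethylmethyleneiminium iodide | C=[N+](C)C.[I-] | starting material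
8 | 3-(dimethylaminomethyl)-2,6,4'-trihydroxy-4-methoxybenzophenone | COc1cc(O)c(C(=O)c2ccc(O)cc2)c(O)c1CN(C)C | intermediate
9 | 3,5-bis(dimethylaminomethyl)-2,6,4'-trihydroxy-4-methoxybenzophenone | COc1c(CN(C)C)c(O)c(C(=O)c2ccc(O)cc2)c(O)c1CN(C)C | intermediate
10 | 2-methylprop-1-enylmagnesium bromide | CC(C)=C[Mg]Br | starting material
11 | 2,6,4'-trihydroxy-4-methoxy-3,5-bis[(trimethylammonio)methyl]benzophenone diiodide | COc1c(C[N+](C)(C)C)c(O)c(C(=O)c2ccc(O)cc2)c(O)c1C[N+](C)(C)C.[I-].[I-] | intermediate
12 | 3-hydroxy-2-(4-hydroxybenzoyl)-5-methoxy-6-methylidene-4-[(trimethylammonio)methyl]cyclohexa-2,4-dien-1-one iodide | C=C1C(=O)C(C(=O)c2ccc(O)cc2)=C(O)C(C[N+](C)(C)C)=C1OC.[I-] | intermediate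
13 | 2,6,4'-trihydroxy-4-methoxy-3-(3-methylbut-2-enyl)-5-[(trimethylammonio)methyl]benzophenone iodide | COc1c(CC=C(C)C)c(O)c(C(=O)c2ccc(O)cc2)c(O)c1C[N+](C)(C)C.[I-] | intermediate
14 | 3-hydroxy-2-(4-hydroxybenzoyl)-5-methoxy-4-(3-methylbut-2-enyl)-6-methylidenecyclohexa-2,4-dien-1-one | C=C1C(=O)C(C(=O)c2ccc(O)cc2)=C(O)C(CC=C(C)C)=C1OC | intermediate
15 | vismiaphenone D, 2,6,4'-trihydroxy-4-methoxy-3,5-bis(3-methylbut-2-enyl)benzophenone (achiral) | COc1c(CC=C(C)C)c(O)c(C(=O)c2ccc(O)cc2)c(O)c1CC=C(C)C | target

## Step count and least certain steps

Total step count: 4. Longest linear sequence: 4 steps (from 1 or 2 to 15).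

**Step 4 (key step).** Several processes could spoil it.
- N-methylation may be incomplete or unselective, because 9 is partly zwitterionic (protonated amine, phenoxide).
- 11 and its magnesium salts may dissolve poorly in THF. The quinone methides would then be released in a phase short of nucleophile and condense with phenoxide oxygens.
- 1,2-Addition to the ketone may occur if the phenoxide deactivation is weaker than expected.
- A quinone methide may be captured in a hetero-Diels–Alder reaction by the alkene set free when 10 is protonated.

The fallback sets out from 9 and returns at 15. Refluxing 9 in ethanol should exchange both dimethylamino groups for ethoxy groups through the same quinone methides, the volatile amine escaping. This gives 3,5-bis(ethoxymethyl)-2,6,4'-trihydroxy-4-methoxybenzophenone F1, a neutral compound that can be chromatographed. Reagent 10 is converted with triisopropyl borate, then anhydrous acid, into diisopropyl (2-methylprop-1-enyl)boronate F2. Heating F1 with F2 and catalytic 2,2'-biphenol in toluene over molecular sieves lets the ortho phenol bind to boron. The ethoxy group then leaves, and the alkenyl group migrates from boron to the exocyclic carbon of the boron-bound quinone methide. This is the known diol-catalysed alkenylboronate addition to ortho-quinone methides made from ortho-hydroxybenzyl ethers. A boronate does not add to a diaryl ketone and needs no strong base. The quinone methide is present only at low stationary concentration, with its nucleophile tied to its own oxygen.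

**Step 3.** The likely failure is premature loss of amine from 8, followed by attack of an open ring carbon of 6 or 8 on the resulting quinone methide. This methylene-bridged dimerisation is typical of acylphloroglucinols. Some aminomethylation of ring B and losses in isolating the amphoteric product are also possible.

The fallback sets out from 6 and returns at 15. Condensation of 6 with 1-(hydroxymethyl)benzotriazole in hot acetic acid, the known benzotriazolylmethylation of phenols, should give 3,5-bis(benzotriazol-1-ylmethyl)-2,6,4'-trihydroxy-4-methoxybenzophenone F3. This compound is neutral and not amphoteric. F3 needs no quaternisation. Excess 10 in THF/toluene with warming deprotonates it, the magnesium phenoxides expel benzotriazolide, and the quinone methides are captured as in step 4. The displacement of benzotriazole from ortho-(benzotriazolylmethyl)phenols by Grignard reagents is known. This path bypasses 9 and 11.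

**Step 2.** The cleavage may stall at 5, because the first boron chelate ties up the carbonyl oxygen. Forcing it may then cost the C4 methyl group, and benzyl transfer to C3/C5 may not be fully suppressed.

The fallback sets out from 2 and returns at 6, replacing selective cleavage by orthogonal protection.
- Acid 2 is converted (oxalyl chloride, then N,O-dimethylhydroxylamine) into the Weinreb amide 4-(benzyloxy)-N-methoxy-N-methylbenzamide F4.
- Commercial 5-methoxyresorcinol is protected with chloromethyl methyl ether and Hünig's base as 1-methoxy-3,5-bis(methoxymethoxy)benzene F5.
- n-BuLi in THF lithiates F5 between the two stronger directing acetal groups, giving 4-methoxy-2,6-bis(methoxymethoxy)phenyllithium F6.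
- Addition of F6 to F4 gives 4'-benzyloxy-4-methoxy-2,6-bis(methoxymethoxy)benzophenone F7.
- Hydrogenolysis (H2, Pd/C) gives 4'-hydroxy-4-methoxy-2,6-bis(methoxymethoxy)benzophenone F8.
- Dilute HCl in methanol then removes both acetals to give 6. No alkene is yet present, so hydrogen and acid are harmless.

## Further compounds

F1 | step 4 | 3,5-bis(ethoxymethyl)-2,6,4'-trihydroxy-4-methoxybenzophenone | CCOCc1c(O)c(C(=O)c2ccc(O)cc2)c(O)c(COCC)c1OC
F2 | step 4 | diisopropyl (2-methylprop-1-enyl)boronate | CC(C)=CB(OC(C)C)OC(C)C
F3 | step 3 | 3,5-bis(benzotriazol-1-ylmethyl)-2,6,4'-trihydroxy-4-methoxybenzophenone | COc1c(Cn2nnc3ccccc23)c(O)c(C(=O)c2ccc(O)cc2)c(O)c1Cn1nnc2ccccc12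
F4 | step 2 | 4-(benzyloxy)-N-methoxy-N-methylbenzamide | CON(C)C(=O)c1ccc(OCc2ccccc2)cc1
F5 | step 2 | 1-methoxy-3,5-bis(methoxymethoxy)benzene | COCOc1cc(OC)cc(OCOC)c1
F6 | step 2 | 4-methoxy-2,6-bis(methoxymethoxy)phenyllithium | [Li]c1c(OCOC)cc(OC)cc1OCOC
F7 | step 2 | 4'-benzyloxy-4-methoxy-2,6-bis(methoxymethoxy)benzophenone | COCOc1cc(OC)cc(OCOC)c1C(=O)c1ccc(OCc2ccccc2)cc1
F8 | step 2 | 4'-hydroxy-4-methoxy-2,6-bis(methoxymethoxy)benzophenone | COCOc1cc(OC)cc(OCOC)c1C(=O)c1ccc(O)cc1
A1 | alternative 1 | ketene | C=C=O
A2 | alternative 1 | 1-methoxy-5-methylhex-4-en-1-yne | COC#CCC=C(C)C
A3 | alternative 1 | 3-methoxy-2-(3-methylbut-2-enyl)cyclobut-2-en-1-one | COC1=C(CC=C(C)C)C(=O)C1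
A4 | alternative 1 | 3,5-dimethoxy-2,4-bis(3-methylbut-2-enyl)phenol | COc1cc(O)c(CC=C(C)C)c(OC)c1CC=C(C)C
A5 | alternative 2 | dimethyl 3-methoxy-2,4-bis(3-methylbut-2-enyl)pent-2-enedioate (alkene geometry and C4 configuration left open, both lost on enolisation) | COC(=O)C(CC=C(C)C)=C(OC)C(CC=C(C)C)C(=O)OC
A6 | alternative 2 | 4-allyloxyacetophenone | CC(=O)c1ccc(OCC=C)cc1
A7 | alternative 2 | 4'-O-allyl vismiaphenone D | COc1c(CC=C(C)C)c(O)c(C(=O)c2ccc(OCC=C)cc2)c(O)c1CC=C(C)C
A8 | alternative 3 | 1-[4-methoxy-2,6-bis(methoxymethoxy)-3,5-bis(3-methylbut-2-enyl)phenyl]prop-2-yn-1-one | C#CC(=O)c1c(OCOC)c(CC=C(C)C)c(OC)c(CC=C(C)C)c1OCOC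
A9 | alternative 3 | Danishefsky's diene, (E)-1-methoxy-3-(trimethylsilyloxy)buta-1,3-diene | CO/C=C/C(=C)O[Si](C)(C)C
A10 | alternative 3 | vismiaphenone D 2,6-bis(methoxymethyl) ether | COCOc1c(CC=C(C)C)c(OC)c(CC=C(C)C)c(OCOC)c1C(=O)c1ccc(O)cc1
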